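## Retrosynthetic overview

1. Locants: ring C1–C11 (C11 quaternary, C8 acyloxy carbon, C6/C7 oxirane, C2=C3, C9=C10), side chain C12–C16 (C14 carbinol), C17 = CH2OH carbon on C3. Target ⇒ desilylation; C8 ester by invertive Mitsunobu esterification of the erythro 6,7-epoxy-8-ol; oxirane (second ring) by hydroxyl-directed epoxidation of the macrocyclic 8-ol.
2. Eleven-membered carbocycle (first ring) ⇒ C8–C9 bond by a chromium-catalysed electroreductive Nozaki–Hiyama–Kishi macrocyclisation of an (E)-alkenyl iodide onto the C8 enal.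
3. Seco chain ⇒ two E-selective Wittig olefinations (C2=C3 with a C3–C6/C17 ylide, C6=C7 with the C7–C8 formyl ylide) on the C1–C2 aldehyde that carries C11.
4. C11 quaternary centre ⇒ two anti-selective enolate alkylations of (S)-5-(trityloxymethyl)butyrolactone (L-glutamic acid pool); its carbonyl becomes C10 (alkyne, then alkenyl iodide), its C4–C5 becomes C1–C2.
5. C12–C16 iodide with C14 ⇒ (S)-α-hydroxy-γ-butyrolactone (L-malic acid pool) by methyl addition, methylenation and iodination.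

Assumption: lactones 1 and 6 are taken as purchasable chiral-pool materials (made from L-malic acid and L-glutamic acid).
Abbreviations: TBS = tert-butyldimethylsilyl, TBDPS = tert-butyldiphenylsilyl, Tr = triphenylmethyl.

## Route

Step 1
Reactants: 1 (S)-3-hydroxydihydrofuran-2(3H)-one
Product: 2 (S)-3-(TBSO)dihydrofuran-2(3H)-one
Conditions: TBSCl, imidazole, DMF, rt
Reagents that add atoms: tert-butyldimethylsilyl chloride, CC(C)(C)[Si](C)(C)Cl
Why: Imidazole-promoted silylation protects the purchased C14 carbinol, whose configuration is not touched.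

Step 2
Reactants: 2 (S)-3-(TBSO)dihydrofuran-2(3H)-one
Product: 3 (3S)-3-(TBSO)-2-methyloxolan-2-ol (C2 anomers, ring form of the hydroxy methyl ketone)
Conditions: MeLi (1.05 equiv), THF, −78 °C; AcOH quench at −78 °C
Reagents that add atoms: methyllithium, [Li]C
Why: Mono-addition of an organolithium to a lactone stops at the lithium hemiketal at −78 °C (helped by the α-silyloxy group) and gives the methyl ketone/lactol on quench, with no new stereocentre of consequence.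

Step 3
Reactants: 3 (3S)-3-(TBSO)-2-methyloxolan-2-ol
Product: 4 (S)-3-(TBSO)-4-methylpent-4-en-1-ol
Conditions: Ph3PCH3Br (3 equiv), KOtBu (2.9 equiv), THF, 0 °C → rt
Reagents that add atoms: methylenetriphenylphosphorane (from methyltriphenylphosphonium bromide and KOtBu), C=P(c1ccccc1)(c1ccccc1)c1ccccc1
Why: Wittig methylenation of the open hydroxy-ketone tautomer builds the isopropenyl group, and addition to the methyl ketone outruns enolisation so C14 keeps its configuration.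

Step 4
Reactants: 4 (S)-3-(TBSO)-4-methylpent-4-en-1-ol
Product: 5 (S)-tert-butyl[(5-iodo-2-methylpent-1-en-3-yl)oxy]dimethylsilane
Conditions: I2, PPh3, imidazole, CH2Cl2, 0 °C → rt
Reagents that add atoms: iodine, [I][I]
Why: Appel-type iodination (Garegg–Samuelsson conditions) converts the primary alcohol into the iodide without affecting the allylic silyl ether.

Step 5
Reactants: 6 (S)-5-[(trityloxy)methyl]dihydrofuran-2(3H)-one; 5 (S)-tert-butyl[(5-iodo-2-methylpent-1-en-3-yl)oxy]dimethylsilane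
Product: 7 (3R,5S)-3-[(3S)-3-(TBSO)-4-methylpent-4-en-1-yl]-5-[(trityloxy)methyl]dihydrofuran-2(3H)-one
Conditions: LiN(iPr)2, THF, −78 °C; then 5, HMPA, −78 → −30 °C
Reagents that add atoms: none
Why: SN2 alkylation of the lactone lithium enolate with the primary iodide, the electrophile entering anti to the C5 trityloxymethyl group (trans product), a centre that is re-enolised in step 6.

Step 6
Reactants: 7 (3R,5S)-3-[(3S)-3-(TBSO)-4-methylpent-4-en-1-yl]-5-[(trityloxy)methyl]dihydrofuran-2(3H)-one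
Product: 8 (3S,5S)-3-[(3S)-3-(TBSO)-4-methylpent-4-en-1-yl]-3-methyl-5-[(trityloxy)methyl]dihydrofuran-2(3H)-one
Conditions: LiN(iPr)2, THF, −78 °C; then MeI, −78 → −40 °C
Reagents that add atoms: iodomethane, CI
Why: Second enolate alkylation in which methyl iodide again attacks the face anti to the trityloxymethyl group, so the quaternary centre (later C11, S) is set by the purchased lactone stereocentre (1,3-induction of the Tomioka type, typically >15:1).

Step 7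
Reactants: 8 (3S,5S)-3-[(3S)-3-(TBSO)-4-methylpent-4-en-1-yl]-3-methyl-5-[(trityloxy)methyl]dihydrofuran-2(3H)-one
Product: 10 (2S,4S,7S)-7-(TBSO)-4-ethynyl-4,8-dimethyl-1-(trityloxy)non-8-en-2-ol, via lactol 9 (not isolated)
Conditions: iBu2AlH, CH2Cl2, −78 °C; then MeOH, K2CO3, dimethyl (1-diazo-2-oxopropyl)phosphonate, −78 °C → rt
Reagents that add atoms: dimethyl (1-diazo-2-oxopropyl)phosphonate, COP(=O)(OC)C(=[N+]=[N-])C(C)=O
Why: Half-reduction of the lactone to the lactol and Ohira–Bestmann (Seyferth–Gilbert) homologation of its open aldehyde form in the same flask turn the lactone carbonyl into the C10≡C9 alkyne and free the secondary hydroxyl, no stereocentre being touched.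

Step 8
Reactants: 10 (2S,4S,7S)-7-(TBSO)-4-ethynyl-4,8-dimethyl-1-(trityloxy)non-8-en-2-ol
Product: 11 (2S,4S,7S)-7-(TBSO)-4-[(E)-2-iodoethenyl]-4,8-dimethyl-1-(trityloxy)non-8-en-2-ol
Conditions: Cp2Zr(H)Cl (2.5 equiv), THF, rt; then I2, 0 °C
Reagents that add atoms: iodine, [I][I]
Why: Hydrozirconation of the terminal alkyne (syn addition, zirconium at the terminus, much faster than at the 1,1-disubstituted alkene) followed by iodinolysis with retention gives the (E)-alkenyl iodide.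

Step 9
Reactants: 11 (2S,4S,7S)-7-(TBSO)-4-[(E)-2-iodoethenyl]-4,8-dimethyl-1-(trityloxy)non-8-en-2-ol
Product: 13 (3S,6S)-6-(TBSO)-3-[(E)-2-iodoethenyl]-3,7-dimethyloct-7-enal, via diol 12 (not isolated)
Conditions: TsOH·H2O (10 mol %), MeOH/CH2Cl2, 0 °C; then NaHCO3, NaIO4, THF/H2O, 0 °C → rt
Reagents that add atoms: none
Why: Acid-catalysed methanolysis of the trityl ether (the hindered secondary TBS ether survives) and periodate glycol cleavage (Malaprade reaction) excise the spent lactone stereocentre and leave the C2 aldehyde.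

Step 10
Reactants: 14 ethyl (triphenylphosphoranylidene)acetate; 15 3-bromo-1,1-dimethoxypropane
Product: 17 ethyl 5,5-dimethoxy-2-(triphenylphosphoranylidene)pentanoate, via phosphonium bromide 16 (not isolated)
Conditions: NaI (10 mol %), MeCN, 80 °C; then 1 M aq NaOH, CH2Cl2, 0 °C
Reagents that add atoms: none
Why: C-alkylation of the stabilised ylide by the primary bromide (iodide catalysis) gives the phosphonium salt, which aqueous base deprotonates to the α-substituted stabilised ylide.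

Step 11
Reactants: 13 (3S,6S)-6-(TBSO)-3-[(E)-2-iodoethenyl]-3,7-dimethyloct-7-enal; 17 ethyl 5,5-dimethoxy-2-(triphenylphosphoranylidene)pentanoate
Product: 18 ethyl (2E,5S,8S)-8-(TBSO)-2-(3,3-dimethoxypropyl)-5-[(E)-2-iodoethenyl]-5,9-dimethyldeca-2,9-dienoate
Conditions: toluene, 90 °C
Reagents that add atoms: none
Why: Wittig olefination with an α-branched stabilised ylide gives the (E)-trisubstituted enoate (ester trans to C1, usually >95:5), which is the ring-cis C2=C3 geometry of the target.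

Step 12
Reactants: 18 ethyl (2E,5S,8S)-8-(TBSO)-2-(3,3-dimethoxypropyl)-5-[(E)-2-iodoethenyl]-5,9-dimethyldeca-2,9-dienoate
Product: 19 (2E,5S,8S)-8-(TBSO)-2-(3,3-dimethoxypropyl)-5-[(E)-2-iodoethenyl]-5,9-dimethyldeca-2,9-dien-1-ol
Conditions: iBu2AlH (2.5 equiv), CH2Cl2, −78 °C
Reagents that add atoms: none
Why: 1,2-Reduction of the conjugated ester by the aluminium hydride gives the C17 allylic alcohol while acetal, silyl ether and alkenyl iodide are inert at −78 °C.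

Step 13
Reactants: 19 (2E,5S,8S)-8-(TBSO)-2-(3,3-dimethoxypropyl)-5-[(E)-2-iodoethenyl]-5,9-dimethyldeca-2,9-dien-1-ol
Product: 20 (2E,5S,8S)-8-(TBSO)-1-(TBDPSO)-2-(3,3-dimethoxypropyl)-5-[(E)-2-iodoethenyl]-5,9-dimethyldeca-2,9-diene
Conditions: TBDPSCl, imidazole, DMF, rt
Reagents that add atoms: tert-butyldiphenylsilyl chloride, CC(C)(C)[Si](Cl)(c1ccccc1)c1ccccc1
Why: Silylation gives an acid-stable ether that survives acetal hydrolysis and keeps the C17 hydroxyl from directing the later epoxidation to C2=C3.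

Step 14
Reactants: 20 (2E,5S,8S)-8-(TBSO)-1-(TBDPSO)-2-(3,3-dimethoxypropyl)-5-[(E)-2-iodoethenyl]-5,9-dimethyldeca-2,9-diene
Product: 21 (4E,7S,10S)-10-(TBSO)-4-[(TBDPSO)methyl]-7-[(E)-2-iodoethenyl]-7,11-dimethyldodeca-4,11-dienal
Conditions: PPTS (20 mol %), acetone/H2O 10:1, 50 °C
Reagents that add atoms: water, O
Why: Mild acid-catalysed hydrolysis of the dimethyl acetal frees the C6 aldehyde while both silyl ethers survive.

Step 15
Reactants: 21 (4E,7S,10S)-10-(TBSO)-4-[(TBDPSO)methyl]-7-[(E)-2-iodoethenyl]-7,11-dimethyldodeca-4,11-dienal; 22 2-(triphenylphosphoranylidene)propanal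
Product: 23 (2E,6E,9S,12S)-12-(TBSO)-6-[(TBDPSO)methyl]-9-[(E)-2-iodoethenyl]-2,9,13-trimethyltetradeca-2,6,13-trienal
Conditions: toluene, 80 °C
Reagents that add atoms: none
Why: Wittig reaction with the formyl-stabilised ylide forms C6=C7 as the (E)-2-methyl enal (>95:5) and delivers C8 at the aldehyde oxidation level.

Step 16
Reactants: 23 (2E,6E,9S,12S)-12-(TBSO)-6-[(TBDPSO)methyl]-9-[(E)-2-iodoethenyl]-2,9,13-trimethyltetradeca-2,6,13-trienal
Product: 24 (1S,2E,4S,6E,10E)-4-[(3S)-3-(TBSO)-4-methylpent-4-en-1-yl]-7-[(TBDPSO)methyl]-4,11-dimethylcycloundeca-2,6,10-trien-1-ol (8S,11S,14S in the locants of the overview)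
Conditions: CrCl2 (20 mol %), NiCl2·DME (2 mol %), Cp2ZrCl2 (1.5 equiv), LiCl, Bu4NBF4, DMF, undivided cell, aluminium anode, nickel-foam cathode, 2 mA constant current, syringe-pump addition of 23 (final 2 mM), rt
Reagents that add atoms: none
Why: Proposed new method: a chromium-catalysed electroreductive Nozaki–Hiyama–Kishi macrocyclisation of an alkenyl iodide onto an enal to close an 11-membered carbocycle, whose closest known relatives are the intermolecular electrochemical NHK coupling of alkenyl halides with aldehydes and the stoichiometric CrCl2/NiCl2 NHK macrocyclisation. The cathode reduces trivalent chromium to divalent chromium and NiCl2 to zerovalent nickel, which inserts into the C9–iodine bond with retention of the E geometry; transmetallation gives an alkenylchromium (trivalent) species that adds 1,2 to the C8 aldehyde, Cp2ZrCl2 takes the alkoxide off chromium so that it re-enters the cycle, the chromium mediator keeps the cathode potential above that of direct enal reduction, the aluminium anode is consumed and slow addition keeps the seco compound dilute. C8 is set by macrocyclic substrate control from C11 (large C11 side chain outside the forming ring, s-trans enal attacked on its Si face, expected 8S).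

Step 17
Reactants: 24 (1S,2E,4S,6E,10E)-4-[(3S)-3-(TBSO)-4-methylpent-4-en-1-yl]-7-[(TBDPSO)methyl]-4,11-dimethylcycloundeca-2,6,10-trien-1-ol
Product: 25 (1S,2S,3E,5S,7E,11S)-5-[(3S)-3-(TBSO)-4-methylpent-4-en-1-yl]-8-[(TBDPSO)methyl]-1,5-dimethyl-12-oxabicyclo[9.1.0]dodeca-3,7-dien-2-ol (erythro 6,7-epoxy-8-ol)
Conditions: VO(acac)2 (5 mol %), tBuOOH (1.5 equiv), CH2Cl2, 0 °C → rt
Reagents that add atoms: tert-butyl hydroperoxide, CC(C)(C)OO
Why: Hydroxyl-directed epoxidation by a pentavalent vanadium alkylperoxide (Sharpless–Michaelson type) picks the trisubstituted allylic alkene C6=C7 and, because of A1,2 strain with the C7 methyl, delivers oxygen from the open face through the conformer with the C8–O bond about 45° out of the alkene plane, so the C8 carbinol sets the erythro epoxide (C6 and C7).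

Step 18
Reactants: 25 (1S,2S,3E,5S,7E,11S)-5-[(3S)-3-(TBSO)-4-methylpent-4-en-1-yl]-8-[(TBDPSO)methyl]-1,5-dimethyl-12-oxabicyclo[9.1.0]dodeca-3,7-dien-2-ol; 26 3-methylbut-2-enoic acid
Product: 27 (1R,2R,3E,5S,7E,11S)-5-[(3S)-3-(TBSO)-4-methylpent-4-en-1-yl]-8-[(TBDPSO)methyl]-1,5-dimethyl-12-oxabicyclo[9.1.0]dodeca-3,7-dien-2-yl 3-methylbut-2-enoate
Conditions: PPh3, DIAD, toluene, 0 °C → rt
Reagents that add atoms: none
Why: Mitsunobu esterification displaces the alkoxyphosphonium by carboxylate in an SN2 step, so C8 is inverted to 8R and the erythro epoxy alcohol becomes the threo ester of the target (the C7 descriptor changes from S to R only through CIP priorities), while SN2′ attack at C10 is blocked by the quaternary C11.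

Step 19
Reactants: 27 (1R,2R,3E,5S,7E,11S)-5-[(3S)-3-(TBSO)-4-methylpent-4-en-1-yl]-8-[(TBDPSO)methyl]-1,5-dimethyl-12-oxabicyclo[9.1.0]dodeca-3,7-dien-2-yl 3-methylbut-2-enoate
Product: 28 (1R,2R,3E,5S,7E,11S)-8-(hydroxymethyl)-5-[(3S)-3-hydroxy-4-methylpent-4-en-1-yl]-1,5-dimethyl-12-oxabicyclo[9.1.0]dodeca-3,7-dien-2-yl 3-methylbut-2-enoate (CNP0309478.3)
Conditions: Bu4NF, AcOH (1:1), THF, 0 °C → rt
Reagents that add atoms: none
Why: Buffered fluoride desilylation removes the TBDPS and TBS ethers without touching the senecioate ester or the oxirane and gives the target.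

## Compound list

1 | (S)-3-hydroxydihydrofuran-2(3H)-one | O[C@H]1CCOC1=O | starting material
2 | (S)-3-(TBSO)dihydrofuran-2(3H)-one | CC(C)(C)[Si](C)(C)O[C@H]1CCOC1=O | intermediate
3 | (3S)-3-(TBSO)-2-methyloxolan-2-ol (C2 anomers) | CC(C)(C)[Si](C)(C)O[C@H]1CCOC1(C)O | intermediate
4 | (S)-3-(TBSO)-4-methylpent-4-en-1-ol | C=C(C)[C@@H](O[Si](C)(C)C(C)(C)C)CCO | intermediate
5 | (S)-tert-butyl[(5-iodo-2-methylpent-1-en-3-yl)oxy]dimethylsilane | C=C(C)[C@@H](O[Si](C)(C)C(C)(C)C)CCI | intermediate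
6 | (S)-5-[(trityloxy)methyl]dihydrofuran-2(3H)-one | O=C1CC[C@@H](COC(c2ccccc2)(c2ccccc2)c2ccccc2)O1 | starting material
7 | (3R,5S)-3-[(3S)-3-(TBSO)-4-methylpent-4-en-1-yl]-5-[(trityloxy)methyl]dihydrofuran-2(3H)-one | O=C1[C@H](CC[C@H](O[Si](C)(C)C(C)(C)C)C(C)=C)C[C@@H](COC(c2ccccc2)(c2ccccc2)c2ccccc2)O1 | intermediate
8 | (3S,5S)-3-[(3S)-3-(TBSO)-4-methylpent-4-en-1-yl]-3-methyl-5-[(trityloxy)methyl]dihydrofuran-2(3H)-one | O=C1[C@@](C)(CC[C@H](O[Si](C)(C)C(C)(C)C)C(C)=C)C[C@@H](COC(c2ccccc2)(c2ccccc2)c2ccccc2)O1 | intermediate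
9 | (3S,5S)-3-[(3S)-3-(TBSO)-4-methylpent-4-en-1-yl]-3-methyl-5-[(trityloxy)methyl]oxolan-2-ol (C2 anomers) | OC1[C@@](C)(CC[C@H](O[Si](C)(C)C(C)(C)C)C(C)=C)C[C@@H](COC(c2ccccc2)(c2ccccc2)c2ccccc2)O1 | intermediate (not isolated)
10 | (2S,4S,7S)-7-(TBSO)-4-ethynyl-4,8-dimethyl-1-(trityloxy)non-8-en-2-ol | C#C[C@@](C)(CC[C@H](O[Si](C)(C)C(C)(C)C)C(C)=C)C[C@@H](COC(c1ccccc1)(c1ccccc1)c1ccccc1)O | intermediate
11 | (2S,4S,7S)-7-(TBSO)-4-[(E)-2-iodoethenyl]-4,8-dimethyl-1-(trityloxy)non-8-en-2-ol | I/C=C/[C@@](C)(CC[C@H](O[Si](C)(C)C(C)(C)C)C(C)=C)C[C@@H](COC(c1ccccc1)(c1ccccc1)c1ccccc1)O | intermediate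
12 | (2S,4S,7S)-7-(TBSO)-4-[(E)-2-iodoethenyl]-4,8-dimethylnon-8-ene-1,2-diol | I/C=C/[C@@](C)(CC[C@H](O[Si](C)(C)C(C)(C)C)C(C)=C)C[C@@H](CO)O | intermediate (not isolated)
13 | (3S,6S)-6-(TBSO)-3-[(E)-2-iodoethenyl]-3,7-dimethyloct-7-enal | I/C=C/[C@@](C)(CC[C@H](O[Si](C)(C)C(C)(C)C)C(C)=C)CC=O | intermediate
14 | ethyl (triphenylphosphoranylidene)acetate | CCOC(=O)C=P(c1ccccc1)(c1ccccc1)c1ccccc1 | starting material
15 | 3-bromo-1,1-dimethoxypropane | COC(CCBr)OC | starting material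
16 | (1-ethoxy-5,5-dimethoxy-1-oxopentan-2-yl)triphenylphosphonium bromide | CCOC(=O)C(CCC(OC)OC)[P+](c1ccccc1)(c1ccccc1)c1ccccc1.[Br-] | intermediate (not isolated)
17 | ethyl 5,5-dimethoxy-2-(triphenylphosphoranylidene)pentanoate | CCOC(=O)C(CCC(OC)OC)=P(c1ccccc1)(c1ccccc1)c1ccccc1 | intermediate
18 | ethyl (2E,5S,8S)-8-(TBSO)-2-(3,3-dimethoxypropyl)-5-[(E)-2-iodoethenyl]-5,9-dimethyldeca-2,9-dienoate | CCOC(=O)/C(CCC(OC)OC)=C/C[C@@](C)(/C=C/I)CC[C@H](O[Si](C)(C)C(C)(C)C)C(C)=C | intermediate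
19 | (2E,5S,8S)-8-(TBSO)-2-(3,3-dimethoxypropyl)-5-[(E)-2-iodoethenyl]-5,9-dimethyldeca-2,9-dien-1-ol | OC/C(CCC(OC)OC)=C/C[C@@](C)(/C=C/I)CC[C@H](O[Si](C)(C)C(C)(C)C)C(C)=C | intermediate
20 | (2E,5S,8S)-8-(TBSO)-1-(TBDPSO)-2-(3,3-dimethoxypropyl)-5-[(E)-2-iodoethenyl]-5,9-dimethyldeca-2,9-diene | CC(C)(C)[Si](c1ccccc1)(c1ccccc1)OC/C(CCC(OC)OC)=C/C[C@@](C)(/C=C/I)CC[C@H](O[Si](C)(C)C(C)(C)C)C(C)=C | intermediate
21 | (4E,7S,10S)-10-(TBSO)-4-[(TBDPSO)methyl]-7-[(E)-2-iodoethenyl]-7,11-dimethyldodeca-4,11-dienal | O=CCC/C(CO[Si](c1ccccc1)(c1ccccc1)C(C)(C)C)=C\C[C@@](C)(/C=C/I)CC[C@H](O[Si](C)(C)C(C)(C)C)C(C)=C | intermediate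
22 | 2-(triphenylphosphoranylidene)propanal | CC(C=O)=P(c1ccccc1)(c1ccccc1)c1ccccc1 | starting material
23 | (2E,6E,9S,12S)-12-(TBSO)-6-[(TBDPSO)methyl]-9-[(E)-2-iodoethenyl]-2,9,13-trimethyltetradeca-2,6,13-trienal | O=C/C(C)=C/CC/C(CO[Si](c1ccccc1)(c1ccccc1)C(C)(C)C)=C\C[C@@](C)(/C=C/I)CC[C@H](O[Si](C)(C)C(C)(C)C)C(C)=C | intermediate
24 | (1S,2E,4S,6E,10E)-4-[(3S)-3-(TBSO)-4-methylpent-4-en-1-yl]-7-[(TBDPSO)methyl]-4,11-dimethylcycloundeca-2,6,10-trien-1-ol | C=C(C)[C@@H](O[Si](C)(C)C(C)(C)C)CC[C@]1(C)/C=C/[C@H](O)/C(C)=C/CC/C(CO[Si](c2ccccc2)(c2ccccc2)C(C)(C)C)=C\C1 | intermediate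
25 | (1S,2S,3E,5S,7E,11S)-5-[(3S)-3-(TBSO)-4-methylpent-4-en-1-yl]-8-[(TBDPSO)methyl]-1,5-dimethyl-12-oxabicyclo[9.1.0]dodeca-3,7-dien-2-ol | C=C(C)[C@@H](O[Si](C)(C)C(C)(C)C)CC[C@]1(C)/C=C/[C@H](O)[C@]2(C)O[C@H]2CC/C(CO[Si](c3ccccc3)(c3ccccc3)C(C)(C)C)=C\C1 | intermediate
26 | 3-methylbut-2-enoic acid | CC(C)=CC(=O)O | starting material
27 | (1R,2R,3E,5S,7E,11S)-5-[(3S)-3-(TBSO)-4-methylpent-4-en-1-yl]-8-[(TBDPSO)methyl]-1,5-dimethyl-12-oxabicyclo[9.1.0]dodeca-3,7-dien-2-yl 3-methylbut-2-enoate | C=C(C)[C@@H](O[Si](C)(C)C(C)(C)C)CC[C@]1(C)/C=C/[C@@H](OC(=O)C=C(C)C)[C@]2(C)O[C@H]2CC/C(CO[Si](c3ccccc3)(c3ccccc3)C(C)(C)C)=C\C1 | intermediate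
28 | (1R,2R,3E,5S,7E,11S)-8-(hydroxymethyl)-5-[(3S)-3-hydroxy-4-methylpent-4-en-1-yl]-1,5-dimethyl-12-oxabicyclo[9.1.0]dodeca-3,7-dien-2-yl 3-methylbut-2-enoate | C=C(C)[C@@H](O)CC[C@]1(C)/C=C/[C@@H](OC(=O)C=C(C)C)[C@]2(C)O[C@H]2CC/C(CO)=C\C1 | target

## Step count and risks

Total step count: 19. Longest linear sequence: 18 steps (1 → 28 through steps 1–9 and 11–19; step 10 is the side branch).

Steps most likely to fail:

Step 16 (the proposed electrochemical macrocyclisation). Risks are competing direct enal reduction or oligomerisation, and above all the sense of induction at C8, which rests on a conformational model and was not computed. The fallback uses known chemistry, closes the ring at C6=C7 instead, sets out from 20 and comes back at 24. An intermolecular stoichiometric NHK coupling of 20 with diethyl (1-oxopropan-2-yl)phosphonate (CrCl2, catalytic NiCl2, DMSO) gives diethyl [(4E,6S,9S)-9-(TBSO)-6-{(2E)-3-[(TBDPSO)methyl]-6,6-dimethoxyhex-2-en-1-yl}-3-hydroxy-6,10-dimethylundeca-4,10-dien-2-yl]phosphonate F6. Dess–Martin oxidation gives the β-keto phosphonate diethyl [(4E,6S,9S)-9-(TBSO)-6-{(2E)-3-[(TBDPSO)methyl]-6,6-dimethoxyhex-2-en-1-yl}-6,10-dimethyl-3-oxoundeca-4,10-dien-2-yl]phosphonate F7. PPTS in wet acetone then frees the aldehyde diethyl [(4E,6S,9S)-9-(TBSO)-6-{(2E)-3-[(TBDPSO)methyl]-6-oxohex-2-en-1-yl}-6,10-dimethyl-3-oxoundeca-4,10-dien-2-yl]phosphonate F8. A Horner–Wadsworth–Emmons macrocyclisation (LiCl, DBU, MeCN, 1 mM) closes the ring to the cross-conjugated dienone (2E,4S,6E,10E)-4-[(3S)-3-(TBSO)-4-methylpent-4-en-1-yl]-7-[(TBDPSO)methyl]-4,11-dimethylcycloundeca-2,6,10-trien-1-one F9. Luche reduction (NaBH4, CeCl3·7H2O, MeOH, −78 °C) from the open face of the macrocycle then gives 24. F9 is also reached by Dess–Martin oxidation of 24, so it serves as a second, independently controlled entry to C8 should the electrolysis favour the 8R epimer.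

Step 18 (Mitsunobu inversion at a hindered, allylic, epoxide-flanked carbinol with a weakly acidic unsaturated acid). Risks are no reaction, elimination or partial retention. The fallback sets out from 25 and comes back at 27. ClCH2SO2Cl and pyridine in CH2Cl2 at 0 °C give the sulfonate (1R,2S,3E,5S,7E,11S)-5-[(3S)-3-(TBSO)-4-methylpent-4-en-1-yl]-8-[(TBDPSO)methyl]-1,5-dimethyl-12-oxabicyclo[9.1.0]dodeca-3,7-dien-2-yl chloromethanesulfonate F10. This is displaced with inversion by caesium 3-methylbut-2-enoate (from 26 and Cs2CO3) with 18-crown-6 in toluene at 60 °C to give 27.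

Step 5 (alkylation of a lactone enolate with an unactivated primary iodide, where E2 and proton transfer compete). The fallback replaces the SN2 step by aldol condensation and conjugate reduction, sets out from 4 and 6 and comes back at 7. Dess–Martin oxidation of 4 gives (S)-3-(TBSO)-4-methylpent-4-enal F1. Addition of the lithium enolate of 6 (LiN(iPr)2, THF, −78 °C) gives the aldol adducts (5S)-3-[(3S)-3-(TBSO)-1-hydroxy-4-methylpent-4-en-1-yl]-5-[(trityloxy)methyl]dihydrofuran-2(3H)-one F2. MsCl and Et3N give the methanesulfonate (3S)-3-(TBSO)-4-methyl-1-{(5S)-2-oxo-5-[(trityloxy)methyl]oxolan-3-yl}pent-4-en-1-yl methanesulfonate F3, and DBU eliminates it to (3E,5S)-3-[(3S)-3-(TBSO)-4-methylpent-4-en-1-ylidene]-5-[(trityloxy)methyl]dihydrofuran-2(3H)-one F4. Conjugate reduction with [(Ph3P)CuH]6 in toluene gives 7 together with its C3 epimer (3S,5S)-3-[(3S)-3-(TBSO)-4-methylpent-4-en-1-yl]-5-[(trityloxy)methyl]dihydrofuran-2(3H)-one F5. Both give the same enolate in step 6, so the mixture is carried on as 7.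

## Further compounds

F1 | step 5 | (S)-3-(TBSO)-4-methylpent-4-enal | C=C(C)[C@@H](O[Si](C)(C)C(C)(C)C)CC=O
F2 | step 5 | (5S)-3-[(3S)-3-(TBSO)-1-hydroxy-4-methylpent-4-en-1-yl]-5-[(trityloxy)methyl]dihydrofuran-2(3H)-one | O=C1C(C(O)C[C@H](O[Si](C)(C)C(C)(C)C)C(C)=C)C[C@@H](COC(c2ccccc2)(c2ccccc2)c2ccccc2)O1
F3 | step 5 | (3S)-3-(TBSO)-4-methyl-1-{(5S)-2-oxo-5-[(trityloxy)methyl]oxolan-3-yl}pent-4-en-1-yl methanesulfonate | O=C1C(C(OS(C)(=O)=O)C[C@H](O[Si](C)(C)C(C)(C)C)C(C)=C)C[C@@H](COC(c2ccccc2)(c2ccccc2)c2ccccc2)O1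
F4 | step 5 | (3E,5S)-3-[(3S)-3-(TBSO)-4-methylpent-4-en-1-ylidene]-5-[(trityloxy)methyl]dihydrofuran-2(3H)-one | O=C1/C(=C/C[C@H](O[Si](C)(C)C(C)(C)C)C(C)=C)C[C@@H](COC(c2ccccc2)(c2ccccc2)c2ccccc2)O1
F5 | step 5 | (3S,5S)-3-[(3S)-3-(TBSO)-4-methylpent-4-en-1-yl]-5-[(trityloxy)methyl]dihydrofuran-2(3H)-one | O=C1[C@@H](CC[C@H](O[Si](C)(C)C(C)(C)C)C(C)=C)C[C@@H](COC(c2ccccc2)(c2ccccc2)c2ccccc2)O1
F6 | step 16 | diethyl [(4E,6S,9S)-9-(TBSO)-6-{(2E)-3-[(TBDPSO)methyl]-6,6-dimethoxyhex-2-en-1-yl}-3-hydroxy-6,10-dimethylundeca-4,10-dien-2-yl]phosphonate | CC(C)(C)[Si](c1ccccc1)(c1ccccc1)OC/C(CCC(OC)OC)=C/C[C@@](C)(/C=C/C(O)C(C)P(=O)(OCC)OCC)CC[C@H](O[Si](C)(C)C(C)(C)C)C(C)=C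
F7 | step 16 | diethyl [(4E,6S,9S)-9-(TBSO)-6-{(2E)-3-[(TBDPSO)methyl]-6,6-dimethoxyhex-2-en-1-yl}-6,10-dimethyl-3-oxoundeca-4,10-dien-2-yl]phosphonate | CC(C)(C)[Si](c1ccccc1)(c1ccccc1)OC/C(CCC(OC)OC)=C/C[C@@](C)(/C=C/C(=O)C(C)P(=O)(OCC)OCC)CC[C@H](O[Si](C)(C)C(C)(C)C)C(C)=C
F8 | step 16 | diethyl [(4E,6S,9S)-9-(TBSO)-6-{(2E)-3-[(TBDPSO)methyl]-6-oxohex-2-en-1-yl}-6,10-dimethyl-3-oxoundeca-4,10-dien-2-yl]phosphonate | O=CCC/C(CO[Si](c1ccccc1)(c1ccccc1)C(C)(C)C)=C\C[C@@](C)(/C=C/C(=O)C(C)P(=O)(OCC)OCC)CC[C@H](O[Si](C)(C)C(C)(C)C)C(C)=C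
F9 | step 16 | (2E,4S,6E,10E)-4-[(3S)-3-(TBSO)-4-methylpent-4-en-1-yl]-7-[(TBDPSO)methyl]-4,11-dimethylcycloundeca-2,6,10-trien-1-one | C=C(C)[C@@H](O[Si](C)(C)C(C)(C)C)CC[C@]1(C)/C=C/C(=O)/C(C)=C/CC/C(CO[Si](c2ccccc2)(c2ccccc2)C(C)(C)C)=C\C1
F10 | step 18 | (1R,2S,3E,5S,7E,11S)-5-[(3S)-3-(TBSO)-4-methylpent-4-en-1-yl]-8-[(TBDPSO)methyl]-1,5-dimethyl-12-oxabicyclo[9.1.0]dodeca-3,7-dien-2-yl chloromethanesulfonate | C=C(C)[C@@H](O[Si](C)(C)C(C)(C)C)CC[C@]1(C)/C=C/[C@H](OS(=O)(=O)CCl)[C@]2(C)O[C@H]2CC/C(CO[Si](c3ccccc3)(c3ccccc3)C(C)(C)C)=C\C1
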